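**Remarks (assumptions, one line each)**
- Atom labels C1–C30 (N29; O5, O6, O12, O25, O26) are heavy-atom positions in the target SMILES read left to right.
- Structural correction: the alkenyl unit that becomes C13/C14/C28 must have three carbons. A but-3-yn-1-ol unit puts two CH2 groups between C13 and oxygen, which fits neither C13–C28H2–N nor alkylation of bis(phenylsulfonyl)methane at C14. The silyl ether of prop-2-yn-1-ol (3) is used, and the product of alternative 1 is drawn corrected (A1).
- Spectator changes in the key-step precursor, skeleton unchanged: TBDPS on O–C11 and TBS on O–C28 so the two primary ethers can be told apart; C22–C24 is carried as a methyl propanoate instead of allyl.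
- Compounds 1, 3, 7, 11, 16 and 28 are taken as purchasable; the copper catalyst of step 2 is used as the enantiomer that gives (S)-C10.
- Facial selectivities in steps 4, 6, 12 and 18 are argued by hand from conformational models, not computed.

## Structural features

The target is a heptacyclic amino dilactone built around the cyclopentane C8–C9–C10–C21–C27. A cycloheptane (C10, C13, C14, C15, C16, C20, C21) is cis-fused across C10–C21 and carries a cyclopentene (C16–C17–C18–C19=C20) fused at C16–C20; a δ-lactone (C21–C22–C23–C24–O26–C27) is cis-fused across C21–C27. N29 bridges C8 and C10 through C28–C13 as a piperidine (a 2-azabicyclo[3.2.1]octane with the cyclopentane) and also belongs to a pyrrolidine (N29–C8–C7–C2–C30) that is cis-fused at C2–C7 to a γ-lactone (C2–C3–C4–O6–C7). There are eight stereocentres, six of them contiguous (C7, C8, C27, C21, C10, C13); C10 and C21 are vicinal all-carbon quaternary centres, C8 is an aza-quaternary centre between the carbinol carbons C7 and C27, and C2 is a further quaternary centre. On the cyclopentane, C7, O26, C22 and C11 lie on one face and N29, C20 and C13 on the other. Fragile groups are the two lactones (base, hydride, organometallics), the tertiary amine, the neopentyl primary alcohol and the trisubstituted C19=C20 alkene next to quaternary C21 (acid, electrophiles). The real difficulty is the density of fully substituted carbons around C8–C27–C21–C10 and the stereocontrolled closure of the seven-membered ring. The key step exploits that C16 is the allylic stereocentre of a cyclopentene with no other substituent: C16–C20–C19 is a locally symmetric allyl unit hinged on C21, so every allylic carbonate isomer funnels into one π-allyl complex that the C15 carbanion can close.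

## Logic of the disconnections

**36 ⇐ 35 ⇐ 34.** After the O–Si bond, C2–C30 is cut. The cis-fusion of the two five-membered rings dictates C2, so this quaternary centre needs no external control. The lactone–pyrrolidine bicycle simplifies to a flat butenolide and an N–CH2–S unit. The forward step demands a 5-exo radical attack on a β,β-disubstituted acceptor that outruns simple reduction.

**34 ⇐ 33 ⇐ 31.** N29–C30 and N29–C28 are cut. Nitrogen becomes a primary amine on C8 and C28 a primary alcohol. The N-alkylation can only occur if N already sits on the face of C13, so C8 must be correctly set beforehand.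

**31 ⇐ 30 ⇐ 27 + 29.** C7–C8 is cut (vinylogous Mannich). One bond delivers the aza-quaternary C8 and the whole butenolide, reducing the right-hand half to a ketone (26) and a commercial butenolide (28). The demand is face control at C8 and the relative configuration at C7, placed on the sulfinyl auxiliary of 27.

**26 ⇐ 24 ⇐ 23.** The O26–C24 lactone bond and the C8 carbonyl are traced back to the C27 ketone by α-hydroxylation and ketol transposition. The ketone must sit at C27 for the C21 chemistry but at C8 for amination, so one carbonyl serves twice. The forward step needs a reversible enediol and lactonisation of only the cis isomer, which then fixes C27.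

**23 ⇐ 22 ⇐ 21 (key).** C15–C16 is cut. This removes the cycloheptane and the C16 stereocentre and leaves a cyclopentanone with two acyclic arms; the carbonate configuration is irrelevant. The demand is selection between two rotameric transition states, followed by clean removal of the sulfones.

**21 ⇐ 19 ⇐ 18 ⇐ 17 ⇐ 15 + 16.** C14–C15 is cut (alkylation of 16), and the carbonate is traced to the enone of 18. The forward steps need chemoselective reduction of the enone beside the C27 ketone and differentiation of the C28 and C16 hydroxyls.

**15 ⇐ 14 ⇐ 13 ⇐ 12.** C13–H and C14–O are cut (hydroboration). C13 is stereogenic only because its two oxygenated arms differ, so the arms are told apart on a rigid oxabicyclic ketal that ties C28–O to C27. The demand is attack on one face of the exocyclic methylene of 13.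

**12 ⇐ 10 + 11, and 10 ⇐ 6 + 7.** C21–C22 (Michael) and C20–C21 (enolate alkenylation) are cut. The alkenyl group goes in first, so that C21–H becomes both α and allylic and the second bond is regiodefined. The ketal in 7 keeps C16 non-stereogenic while C21 is made quaternary. The demands are a coupling at an enolate carbon next to quaternary C10, and addition of 11 to the face of C11.

**6 ⇐ 2 + 3 (through 4), and 2 ⇐ 1.** C10–C13 is cut (catalytic enantioselective conjugate addition). This sets C10, from which all other centres except the auxiliary-guided C8/C7 are derived. The enolate regiochemistry must be stored as the silyl enol ether.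

## Other disconnections considered

**Alternative 1:** The cut is through C10–C13 and C21–C22 of the cyclopentanone. In the forward sense the alkenylalane 4 adds to C10 of the silyl-protected enone A2 under chiral copper catalysis and the enolate is trapped at C21 by an allyl electrophile, giving A1 (drawn with the three-carbon alkenyl unit).
- In its favour: it creates quaternary C10 catalytically, makes two C–C bonds in one flask and starts from very simple pieces. On the creation of C10 it is the equal of the chosen plan, which keeps this conjugate addition as step 2. In bonds made per operation it is the better.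
- Against it as the strategy-defining step: no ring is closed and seven of eight stereocentres remain. With allyl placed on C21 first, the later quaternisation must deprotonate an unactivated tertiary C21–H in competition with C8H2. The allyl group also needs three later oxidation-state changes, and its terminal alkene competes with the C13 methylene in hydroboration.
- Comparison: both plans share the copper-mediated alkenyl transfer mechanism. A1 saves one operation at the start and costs about three later.

**Alternative 2:** The cut is C20–C16, C17–C18 and C18–C19. In the forward sense the enyne A4, with an ethynyl group on C21 and a terminal alkene at C16=C17, undergoes a Pauson–Khand reaction with Co2(CO)8 to give the enone A3.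
- In its favour: two rings and three C–C bonds form in one step at a late, convergent stage, and C16 would be set by the rigid polycycle. In bond-forming power at the key step it is clearly the better.
- Against it here: the tether closes a seven-membered ring, a demanding case for this cycloaddition. The tertiary amine can bind cobalt, and amine-oxide promoters cannot be used beside it. The C18 carbonyl is surplus and must be removed in about three steps without moving the C19=C20 alkene. C16 is not stereoconvergent.
- Comparison: the chosen step makes one bond, but on a simple intermediate, under neutral conditions and with no atoms to delete. Overall step economy is judged equal or slightly in favour of the chosen plan; risk concentration is lower in the chosen plan.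

**Alternative 3:** The cut is C8–C27. In the forward sense cathodic reduction of the aldehyde in A6 gives a ketyl radical that adds 5-exo to C8 of the O-methyl ketoxime, giving the amino alcohol A5.
- In its favour: it forges the most congested bond and both heteroatom-bearing centres (C8–N, C27–O) in one reagent-free step. It is convergent, bringing in the γ-lactone with C2 and C7 already set. On control of C2/C7 and on forming the aza-quaternary centre it is the better; the trans N/O relation that such couplings favour matches the target.
- Against it here: the cycloheptane, both quaternary centres and three differentiated protecting groups must be in place first. The ester, lactone and oxime must survive the cathode. The face of C8 is governed by a distant C7 centre and the tether. An N–O cleavage and three ring closures still follow.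
- Comparison: the step count is judged comparable. The chosen plan sets the carbocyclic core earlier and with simpler fragments, but is weaker at C8/C7.

Key step: step 12

## Route

Step 1
Reactants: 1 3-(hydroxymethyl)cyclopent-2-en-1-one
Product: 2 3-[(tert-butyldiphenylsilyloxy)methyl]cyclopent-2-en-1-one
Conditions: TBDPSCl, imidazole, CH2Cl2, 0 → 23 °C
Reagents that add atoms: tert-butyl(chloro)diphenylsilane, CC(C)(C)[Si](Cl)(c1ccccc1)c1ccccc1
Why: Silylation of a primary alcohol; the TBDPS ether on O–C11 must outlast all acidic and basic steps up to step 22 and stay distinguishable from the silyl ether later placed on O–C28.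

Step 2
Reactants: 2 3-[(tert-butyldiphenylsilyloxy)methyl]cyclopent-2-en-1-one; 3 tert-butyldimethyl(prop-2-yn-1-yloxy)silane
Product: 6 (S)-trimethylsilyl enol ether of the conjugate adduct (C21=C27), via alkenylalane 4 (not isolated), via aluminium enolate 5 (not isolated)
Conditions: 3, DIBAL-H, Ni(dppp)Cl2 (3 mol %), THF, 4 °C; then 2, Cu(OTf)2 (5 mol %), chiral sulfonate-bearing NHC ligand (5 mol %), −30 °C; then TMSOTf, −78 → 0 °C
Reagents that add atoms: trimethylsilyl trifluoromethanesulfonate, C[Si](C)(C)OS(=O)(=O)C(F)(F)F
Why: Nickel-catalysed α-selective hydroalumination gives the 1,1-disubstituted alkenylalane, which adds to the β-substituted enone under copper–NHC catalysis (catalytic enantioselective conjugate addition forming an all-carbon quaternary centre). The ligand enantiomer is chosen to give (S)-C10, and O-silylation of the aluminium enolate stores the C21=C27 enolate regiochemistry for step 3.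

Step 3
Reactants: 6 (S)-trimethylsilyl enol ether of the conjugate adduct; 7 6-bromo-1,4-dioxaspiro[4.4]non-6-ene
Product: 10 2-(1,4-dioxaspiro[4.4]non-6-en-6-yl)cyclopentanone (C21 epimers), via lithium enolate 8 (not isolated), via chlorozinc enolate 9 (not isolated)
Conditions: MeLi, THF, 0 °C; ZnCl2, −20 °C; then 7, Pd(dba)2 (5 mol %), P(t-Bu)3 (10 mol %), 23 → 50 °C
Reagents that add atoms: none
Why: The silyl enol ether is cleaved to the regiodefined enolate, which is coupled at C21 with the alkenyl bromide (palladium-catalysed α-alkenylation of a ketone enolate; the zinc enolate does not drift to the C8 side). The C21 epimer mixture is harmless because C21 is re-enolised in step 4, and the ketal keeps C16 free of a stereocentre.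

Step 4
Reactants: 10 2-(1,4-dioxaspiro[4.4]non-6-en-6-yl)cyclopentanone; 11 methyl acrylate
Product: 12 C21-quaternary keto ester (C22 cis to C11)
Conditions: KOt-Bu (0.2 equiv), THF/t-BuOH, −20 → 0 °C
Reagents that add atoms: none
Why: C21–H is now α to the ketone and allylic, so base gives the extended dienolate C27(O)=C21–C20=C19 and not the C8 enolate, and Michael addition occurs at the α-carbon (deconjugative α-alkylation of a dienolate). The acrylate is expected to approach anti to the α-branched C13 substituent on C10, placing C22 cis to C11 and the cyclopentenyl group cis to C13.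

Step 5
Reactants: 12 C21-quaternary keto ester
Product: 13 oxabicyclic methyl ketal with exocyclic C13=C14
Conditions: CSA (0.1 equiv), MeOH, HC(OMe)3, 0 → 23 °C
Reagents that add atoms: methanol, CO
Why: Acid removes the primary allylic TBS ether (TBDPS ether and dioxolane persist), and the freed C28 hydroxyl closes with methanol onto the C27 ketone (intramolecular mixed ketalisation, six-membered ring). The resulting 2-oxabicyclo[3.2.1]octane protects the ketone and locks the C10–C13 bond for step 6.

Step 6
Reactants: 13 oxabicyclic methyl ketal with exocyclic C13=C14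
Product: 14 C14 primary alcohol with C13 set
Conditions: 9-BBN, THF, 0 → 23 °C; then H2O2, pH 7 buffer
Reagents that add atoms: hydrogen peroxide, OO
Why: Hydroboration–oxidation of the exocyclic 1,1-disubstituted alkene; 9-BBN leaves the trisubstituted cyclopentene and the ester alone. In the chair-like oxabicycle the cyclopentenyl group on C21 overhangs the axial face of C13 (as the syn bridge substituent does in bornane-type systems), so hydrogen enters anti to C20 and C14 ends on the side of C20, which is the C13 configuration of the target.

Step 7
Reactants: 14 C14 primary alcohol with C13 set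
Product: 15 C14 primary iodide
Conditions: I2, PPh3, imidazole, CH2Cl2, 0 °C
Reagents that add atoms: iodine, II
Why: Appel-type iodination of a primary alcohol under buffered conditions that leave both ketals intact.

Step 8
Reactants: 15 C14 primary iodide; 16 bis(phenylsulfonyl)methane
Product: 17 C15 bis(phenylsulfonyl)methyl ketal
Conditions: NaH, DMF, 0 → 60 °C
Reagents that add atoms: none
Why: SN2 alkylation of the sodium salt of bis(phenylsulfonyl)methane (pKa about 12) by the primary iodide forms C14–C15; the soft, weakly basic carbanion spares the ester, and both ketones are masked.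

Step 9
Reactants: 17 C15 bis(phenylsulfonyl)methyl ketal
Product: 18 hydroxy enone ketone
Conditions: 1 M HCl, THF, 23 °C
Reagents that add atoms: water, O
Why: Acid hydrolysis of both ketals returns the C27 ketone with the C28 alcohol (in equilibrium with its bicyclic hemiketal) and the cyclopentenone; the neopentyl TBDPS ether and the methyl ester withstand dilute acid at room temperature.

Step 10
Reactants: 18 hydroxy enone ketone
Product: 19 allylic alcohol (C16 epimers)
Conditions: NaBH4, CeCl3·7H2O, MeOH, −78 °C
Reagents that add atoms: none
Why: Luche reduction is expected to reduce the conjugated enone 1,2 in preference to the cyclopentanone flanked by quaternary C21, which is further shielded as its hemiketal. The C16 configuration is deliberately left uncontrolled because step 12 erases it, and the low temperature suppresses Michael addition of the bis-sulfone to the enone.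

Step 11
Reactants: 19 allylic alcohol (C16 epimers)
Product: 21 allylic methyl carbonate (key-step precursor), via silyl ether 20 (not isolated)
Conditions: TBSCl, imidazole, CH2Cl2, −20 → 0 °C; then ClCO2Me, pyridine, DMAP, 0 °C
Reagents that add atoms: tert-butyl(chloro)dimethylsilane, CC(C)(C)[Si](C)(C)Cl; methyl chloroformate, COC(=O)Cl
Why: The primary C28 hydroxyl is silylated faster than the secondary allylic one, which is then acylated to the methyl carbonate (two chemoselective O-functionalisations in one flask). The precursor thus carries distinguishable silyl ethers on C11 and C28.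

Step 12
Reactants: 21 allylic methyl carbonate (key-step precursor)
Product: 22 tricyclic ketone with cycloheptane closed
Conditions: Pd(PPh3)4 (10 mol %), dppe (12 mol %), THF (0.005 M), 65 °C
Reagents that add atoms: none
Why: Zerovalent palladium ionises the allylic methyl carbonate with loss of CO2, and the methoxide set free deprotonates the bis-sulfone (pKa about 12), so no base is added and the C8 protons of the ketone stay untouched. The closest known reaction type is the intramolecular Tsuji–Trost alkylation of bis(phenylsulfonyl)methyl carbanions by allylic carbonates under neutral conditions. Because the cyclopentenyl ring bears no other substituent, both C16 epimers of 21 give π-allyl complexes that interconvert by a half-turn about C20–C21, so the carbonate configuration is erased. C15 attacks the terminus it can reach, anti to palladium, closing the cycloheptane in 7-exo mode (C19=C20 stays outside the new ring) and creating C16. The new centre is controlled by C21 together with C10 and C13: in the rotamer expected to be favoured, the flat C27 carbonyl lies in the allyl plane beside C19–H and the C22 methylene sits on the palladium face, so that C15, held near C20 by the cis relation of C13 and C20, bonds to C16 with H16 syn to C22. The other rotamer forces the C22 methylene into the allyl plane against C19–H (A(1,3) strain) and is expected to lie higher. The step needs C- over O-alkylation, ring closure over oligomerisation (high dilution) and this facial preference; the small chelating dppe is chosen so that the metal fragment penalises the favoured rotamer as little as possible.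

Step 13
Reactants: 22 tricyclic ketone with cycloheptane closed
Product: 23 desulfonylated tricyclic keto ester
Conditions: Mg, MeOH, 23 → 50 °C
Reagents that add atoms: none
Why: Single-electron desulfonylation of the geminal bis-sulfone by magnesium in methanol replaces both C–S bonds by C–H; the isolated alkene, the saturated ester, the silyl ethers and the hindered ketone are not expected to be reduced.

Step 14
Reactants: 23 desulfonylated tricyclic keto ester
Product: 24 C8 α-hydroxy ketone (C8 epimers)
Conditions: KHMDS, THF, −78 °C; 2-(phenylsulfonyl)-3-phenyloxaziridine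
Reagents that add atoms: 2-(phenylsulfonyl)-3-phenyloxaziridine, O=S(=O)(N1OC1c1ccccc1)c1ccccc1
Why: The ketone can enolise only toward C8, and the potassium enolate is hydroxylated by the N-sulfonyloxaziridine (enolate oxidation). The C8 configuration is irrelevant because C8 becomes a carbonyl carbon in step 15.

Step 15
Reactants: 24 C8 α-hydroxy ketone (C8 epimers)
Product: 26 C8 keto δ-lactone, via hydroxy ester 25 (not isolated)
Conditions: DBU (0.5 equiv), toluene, 4 Å MS, 80 °C
Reagents that add atoms: none
Why: Base-mediated α-ketol isomerisation through the enediol moves the carbonyl from C27 to C8, a known behaviour of five-ring ketols next to a quaternary carbon. The C27 hydroxyl that is cis to C22 leaves the equilibrium as the δ-lactone; since the C27 epimers interconvert through the enediol, lactonisation selects the cis-fused isomer with O26 on the face of C22.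

Step 16
Reactants: 26 C8 keto δ-lactone
Product: 27 (R)-N-tert-butanesulfinyl ketimine
Conditions: (R)-t-BuS(O)NH2, Ti(OEt)4, THF, 60 °C
Reagents that add atoms: (R)-2-methylpropane-2-sulfinamide, CC(C)(C)[S@@](=O)N
Why: Titanium-mediated condensation gives the N-sulfinyl ketimine with sulfur anti to the more substituted C27; the sulfinyl group both activates C8=N and directs the next step.

Step 17
Reactants: 28 4-methylfuran-2(5H)-one
Product: 29 tert-butyldimethyl[(4-methylfuran-2-yl)oxy]silane
Conditions: TBSOTf, Et3N, CH2Cl2, 0 °C
Reagents that add atoms: tert-butyldimethylsilyl trifluoromethanesulfonate, CC(C)(C)[Si](C)(C)OS(=O)(=O)C(F)(F)F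
Why: Soft enolisation and O-silylation of the butenolide gives the 2-silyloxyfuran, the vinylogous nucleophile for step 18.

Step 18
Reactants: 27 (R)-N-tert-butanesulfinyl ketimine; 29 tert-butyldimethyl[(4-methylfuran-2-yl)oxy]silane
Product: 30 sulfinamide butenolide (C7–C8 formed)
Conditions: TMSOTf (0.3 equiv), CH2Cl2, −78 °C
Reagents that add atoms: none
Why: Lewis-acid-promoted vinylogous Mannich addition of furan C5 to the N-sulfinyl ketimine forms C7–C8 and the aza-quaternary centre. In the open transition state with S=O syn-periplanar to C=N the nucleophile adds anti to the tert-butyl group, which for the (R)-auxiliary is the face cis to O26 (C7 up, N down). The furan is expected to approach with its C5–H over the ring and its methyl-bearing carbon on the C9 side, giving the C7 configuration shown.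

Step 19
Reactants: 30 sulfinamide butenolide
Product: 31 amino alcohol (C8–NH2 and C28–OH)
Conditions: HCl (4 M in dioxane), MeOH, 0 °C; NaHCO3 work-up
Reagents that add atoms: none
Why: Acid methanolysis cleaves the N–S bond of the sulfinamide and the primary TBS ether, while the TBDPS ether on the neopentyl oxygen persists; any δ-lactone opened by methanol is expected to reclose on concentration.

Step 20
Reactants: 31 amino alcohol (C8–NH2 and C28–OH)
Product: 33 piperidine secondary amine, via bromide 32 (not isolated)
Conditions: PPh3, CBr4, CH2Cl2, 0 °C; then NaHCO3, MeCN, 50 °C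
Reagents that add atoms: none
Why: Appel bromination of the primary alcohol followed by intramolecular N-alkylation (6-exo-tet) closes the piperidine. The hindered tert-alkyl amine is not consumed by the phosphonium reagent, and the mild base avoids epimerising the butenolide γ-carbon C7.

Step 21
Reactants: 33 piperidine secondary amine
Product: 34 N-(phenylsulfanylmethyl) amine
Conditions: aq CH2O, PhSH, EtOH, 23 °C
Reagents that add atoms: formaldehyde, C=O; benzenethiol, Sc1ccccc1
Why: Mannich-type condensation of the secondary amine with formaldehyde and thiophenol gives the N,S-acetal, a precursor of the α-aminomethyl radical; the exocyclic methylene iminium involved is unstrained and the medium is neutral.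

Step 22
Reactants: 34 N-(phenylsulfanylmethyl) amine
Product: 35 silyl ether of the target
Conditions: Bu3SnH (slow addition), AIBN, benzene, 80 °C
Reagents that add atoms: none
Why: Tin-mediated C–S homolysis gives the nucleophilic α-amino radical at C30, which adds 5-exo-trig to the β-carbon C2 of the butenolide; the α-carbonyl radical is then reduced by the stannane (radical conjugate addition). The new ring can only be cis-fused to the lactone, so the quaternary C2 follows from C7.

Step 23
Reactants: 35 silyl ether of the target
Product: 36 CNP0247797.1
Conditions: HF·pyridine, THF, 0 → 23 °C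
Reagents that add atoms: none
Why: Fluoride cleavage of the silyl ether frees the C11 primary alcohol; lactones, tertiary amine and alkene are inert to these conditions.

## Compound list

1 | 3-(hydroxymethyl)cyclopent-2-en-1-one | O=C1CCC(CO)=C1 | starting material
2 | 3-[(tert-butyldiphenylsilyloxy)methyl]cyclopent-2-en-1-one | O=C1CCC(CO[Si](c2ccccc2)(c2ccccc2)C(C)(C)C)=C1 | intermediate
3 | tert-butyldimethyl(prop-2-yn-1-yloxy)silane (silyl ether of prop-2-yn-1-ol) | C#CCO[Si](C)(C)C(C)(C)C | starting material
4 | diisobutyl[3-(tert-butyldimethylsilyloxy)prop-1-en-2-yl]aluminium | C=C(CO[Si](C)(C)C(C)(C)C)[Al](CC(C)C)CC(C)C | intermediate (not isolated)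
5 | diisobutylaluminium enolate of the conjugate adduct, (S) at C10, enolate C21=C27 | CC(C)C[Al](CC(C)C)OC1=C[C@](CO[Si](c2ccccc2)(c2ccccc2)C(C)(C)C)(C(=C)CO[Si](C)(C)C(C)(C)C)CC1 | intermediate (not isolated)
6 | {[(3S)-3-[(tert-butyldiphenylsilyloxy)methyl]-3-[3-(tert-butyldimethylsilyloxy)prop-1-en-2-yl]cyclopent-1-en-1-yl]oxy}trimethylsilane | C[Si](C)(C)OC1=C[C@](CO[Si](c2ccccc2)(c2ccccc2)C(C)(C)C)(C(=C)CO[Si](C)(C)C(C)(C)C)CC1 | intermediate
7 | 6-bromo-1,4-dioxaspiro[4.4]non-6-ene (ethylene ketal of 2-bromocyclopent-2-en-1-one) | BrC1=CCCC12OCCO2 | starting material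
8 | lithium enolate corresponding to 6 | [Li]OC1=C[C@](CO[Si](c2ccccc2)(c2ccccc2)C(C)(C)C)(C(=C)CO[Si](C)(C)C(C)(C)C)CC1 | intermediate (not isolated)
9 | chlorozinc enolate corresponding to 6 | Cl[Zn]OC1=C[C@](CO[Si](c2ccccc2)(c2ccccc2)C(C)(C)C)(C(=C)CO[Si](C)(C)C(C)(C)C)CC1 | intermediate (not isolated)
10 | (3S)-3-[(tert-butyldiphenylsilyloxy)methyl]-3-[3-(tert-butyldimethylsilyloxy)prop-1-en-2-yl]-2-(1,4-dioxaspiro[4.4]non-6-en-6-yl)cyclopentan-1-one, both C21 epimers | O=C1CC[C@@](CO[Si](c2ccccc2)(c2ccccc2)C(C)(C)C)(C(=C)CO[Si](C)(C)C(C)(C)C)C1C3=CCCC34OCCO4 | intermediate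
11 | methyl acrylate | C=CC(=O)OC | starting material
12 | keto ester with quaternary C21: 10 carrying CH2CH2CO2Me on C21, C22 cis to C11 and the cyclopentenyl ketal cis to C13 | O=C1CC[C@@](CO[Si](c2ccccc2)(c2ccccc2)C(C)(C)C)(C(=C)CO[Si](C)(C)C(C)(C)C)[C@@]1(CCC(=O)OC)C3=CCCC34OCCO4 | intermediate
13 | oxabicyclic methyl ketal: C27 bonded to OMe and through O to C28 (2-oxabicyclo[3.2.1]octane, bridgeheads C10 and C27), exocyclic C13=C14 methylene | CO[C@@]12CC[C@@](CO[Si](c3ccccc3)(c3ccccc3)C(C)(C)C)(C(=C)CO1)[C@@]2(CCC(=O)OC)C4=CCCC45OCCO5 | intermediate
14 | C14 primary alcohol of the oxabicyclic ketal, C13 configured with C14 on the side of C20 | CO[C@@]12CC[C@@](CO[Si](c3ccccc3)(c3ccccc3)C(C)(C)C)([C@H](CO)CO1)[C@@]2(CCC(=O)OC)C4=CCCC45OCCO5 | intermediate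
15 | C14 primary iodide of the oxabicyclic ketal | CO[C@@]12CC[C@@](CO[Si](c3ccccc3)(c3ccccc3)C(C)(C)C)([C@H](CI)CO1)[C@@]2(CCC(=O)OC)C4=CCCC45OCCO5 | intermediate
16 | bis(phenylsulfonyl)methane | O=S(=O)(CS(=O)(=O)c1ccccc1)c1ccccc1 | starting material
17 | oxabicyclic ketal carrying CH2CH(SO2Ph)2 on C13 (C14–C15 formed) | CO[C@@]12CC[C@@](CO[Si](c3ccccc3)(c3ccccc3)C(C)(C)C)([C@H](CC(S(=O)(=O)c6ccccc6)S(=O)(=O)c6ccccc6)CO1)[C@@]2(CCC(=O)OC)C4=CCCC45OCCO5 | intermediate
18 | hydroxy enone ketone: C27 ketone, C28 alcohol, 5-oxocyclopent-1-enyl on C21, C15 bis-sulfone | O=C1CC[C@@](CO[Si](c2ccccc2)(c2ccccc2)C(C)(C)C)([C@@H](CO)CC(S(=O)(=O)c3ccccc3)S(=O)(=O)c3ccccc3)[C@@]1(CCC(=O)OC)C4=CCCC4=O | intermediate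
19 | allylic alcohol at C16 (both epimers), C28 alcohol free | O=C1CC[C@@](CO[Si](c2ccccc2)(c2ccccc2)C(C)(C)C)([C@@H](CO)CC(S(=O)(=O)c3ccccc3)S(=O)(=O)c3ccccc3)[C@@]1(CCC(=O)OC)C4=CCCC4O | intermediate
20 | C28 tert-butyldimethylsilyl ether of 19 | O=C1CC[C@@](CO[Si](c2ccccc2)(c2ccccc2)C(C)(C)C)([C@@H](CO[Si](C)(C)C(C)(C)C)CC(S(=O)(=O)c3ccccc3)S(=O)(=O)c3ccccc3)[C@@]1(CCC(=O)OC)C4=CCCC4O | intermediate (not isolated)
21 | key-step precursor: cyclopentanone with C15 bis-sulfone, C28 OTBS, C11 OTBDPS, methyl propanoate on C21 and cyclopentenyl methyl carbonate (both C16 epimers) | O=C1CC[C@@](CO[Si](c2ccccc2)(c2ccccc2)C(C)(C)C)([C@@H](CO[Si](C)(C)C(C)(C)C)CC(S(=O)(=O)c3ccccc3)S(=O)(=O)c3ccccc3)[C@@]1(CCC(=O)OC)C4=CCCC4OC(=O)OC | intermediate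
22 | tricyclic ketone with cycloheptane closed and C16 set (H16 syn to C22), C15 bis-sulfone | O=C1CC[C@@]2(CO[Si](c3ccccc3)(c3ccccc3)C(C)(C)C)[C@H](CC(S(=O)(=O)c4ccccc4)(S(=O)(=O)c4ccccc4)[C@H]5CCC=C5[C@@]12CCC(=O)OC)CO[Si](C)(C)C(C)(C)C | intermediate
23 | desulfonylated tricyclic keto ester | O=C1CC[C@@]2(CO[Si](c3ccccc3)(c3ccccc3)C(C)(C)C)[C@H](CC[C@H]4CCC=C4[C@@]12CCC(=O)OC)CO[Si](C)(C)C(C)(C)C | intermediate
24 | α-hydroxy ketone: OH on C8 (both epimers), ketone at C27 | O=C1C(O)C[C@@]2(CO[Si](c3ccccc3)(c3ccccc3)C(C)(C)C)[C@H](CC[C@H]4CCC=C4[C@@]12CCC(=O)OC)CO[Si](C)(C)C(C)(C)C | intermediate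
25 | transposed ketol: ketone at C8, C27 hydroxyl cis to C22, methyl ester | O=C1C[C@@]2(CO[Si](c3ccccc3)(c3ccccc3)C(C)(C)C)[C@H](CC[C@H]4CCC=C4[C@@]2(CCC(=O)OC)[C@@H]1O)CO[Si](C)(C)C(C)(C)C | intermediate (not isolated)
26 | keto δ-lactone: ketone at C8, O26–C24 lactone cis-fused at C21–C27 | O=C1C[C@@]2(CO[Si](c3ccccc3)(c3ccccc3)C(C)(C)C)[C@H](CC[C@H]4CCC=C4[C@]25CCC(=O)O[C@H]15)CO[Si](C)(C)C(C)(C)C | intermediate
27 | (R)-N-tert-butanesulfinyl ketimine at C8 (sulfur anti to C27) | CC(C)(C)[S@@](=O)N=C1C[C@@]2(CO[Si](c3ccccc3)(c3ccccc3)C(C)(C)C)[C@H](CC[C@H]4CCC=C4[C@]25CCC(=O)O[C@H]15)CO[Si](C)(C)C(C)(C)C | intermediate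
28 | 4-methylfuran-2(5H)-one | CC1=CC(=O)OC1 | starting material
29 | tert-butyldimethyl[(4-methylfuran-2-yl)oxy]silane | Cc1coc(O[Si](C)(C)C(C)(C)C)c1 | intermediate
30 | vinylogous Mannich adduct: (R)-sulfinamide nitrogen on C8, 4-methylbutenolide attached through C7 | CC1=CC(=O)O[C@@H]1[C@]2(N[S@](=O)C(C)(C)C)C[C@@]3(CO[Si](c4ccccc4)(c4ccccc4)C(C)(C)C)[C@H](CC[C@H]5CCC=C5[C@]36CCC(=O)O[C@H]26)CO[Si](C)(C)C(C)(C)C | intermediate
31 | amino alcohol: primary amine on C8, primary alcohol at C28 | CC1=CC(=O)O[C@@H]1[C@]2(N)C[C@@]3(CO[Si](c4ccccc4)(c4ccccc4)C(C)(C)C)[C@H](CC[C@H]5CCC=C5[C@]36CCC(=O)O[C@H]26)CO | intermediate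
32 | amino bromide (C28–Br) | CC1=CC(=O)O[C@@H]1[C@]2(N)C[C@@]3(CO[Si](c4ccccc4)(c4ccccc4)C(C)(C)C)[C@H](CC[C@H]5CCC=C5[C@]36CCC(=O)O[C@H]26)CBr | intermediate (not isolated)
33 | piperidine: secondary amine N29 bridging C8 and C28 | CC1=CC(=O)O[C@@H]1[C@]23C[C@@]4(CO[Si](c5ccccc5)(c5ccccc5)C(C)(C)C)[C@H](CC[C@H]6CCC=C6[C@]47CCC(=O)O[C@H]27)CN3 | intermediate
34 | N-(phenylsulfanylmethyl) derivative of 33 | CC1=CC(=O)O[C@@H]1[C@]23C[C@@]4(CO[Si](c5ccccc5)(c5ccccc5)C(C)(C)C)[C@H](CC[C@H]6CCC=C6[C@]47CCC(=O)O[C@H]27)CN3CSc8ccccc8 | intermediate
35 | O11-tert-butyldiphenylsilyl ether of the target | C[C@@]12CC(=O)O[C@@H]1[C@]13C[C@@]4(CO[Si](c5ccccc5)(c5ccccc5)C(C)(C)C)[C@H](CC[C@H]6CCC=C6[C@]47CCC(=O)O[C@H]17)CN3C2 | intermediate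
36 | CNP0247797.1 | C[C@@]12CC(=O)O[C@@H]1[C@]13C[C@@]4(CO)[C@H](CC[C@H]5CCC=C5[C@]45CCC(=O)O[C@H]15)CN3C2 | target

## Step count and least certain steps

Total: 23 steps. Longest linear sequence: 22 steps (steps 1–16 and 18–23; step 17 is a one-step side branch).

**Step 12 (key step).** The likeliest failure is poor discrimination between the two rotameric π-allyl transition states, giving a mixture at C16, because the preference rests only on A(1,3) strain against the bulk of the metal fragment. Oligomerisation or elimination to a cyclopentadiene could also compete with a slow seven-ring closure. The fallback reverses the order of the two bonds at C15 and sets C16 under catalyst control. It sets out from 15: hydrolysis as in step 9 gives the iodo enone F1, reduction as in step 10 gives the iodo allylic alcohol F2, and silylation with carbonate formation as in step 11 gives the iodo carbonate F3. Intermolecular palladium-catalysed asymmetric allylic alkylation of 16 with F3, using Pd2(dba)3 and (R,R)-N,N′-(cyclohexane-1,2-diyl)bis[2-(diphenylphosphino)benzamide] (or its enantiomer, whichever is matched), selects one of the two allyl termini and gives the allylated bis-sulfone F4. Cs2CO3 in DMF then closes the ring by 7-exo-tet alkylation at C14 and returns to the route at 22.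

**Step 3.** The coupling may stall at reductive elimination, because the enolate carbon C21 is next to quaternary C10 and the alkenyl bromide is flanked by the spiro ketal. Proton transfer from the more acidic product to unreacted enolate would then erode both conversion and regiochemistry. The fallback builds C20–C21 by carbonyl addition. It sets out from 6: the lithium enolate 8 adds at −78 °C to commercial 1,4-dioxaspiro[4.4]nonan-6-one to give the tertiary aldol F5. Dehydration with methyl N-(triethylammoniosulfonyl)carbamate then returns to the route at 10; if the conjugated C20=C21 isomer forms instead, it gives the same dienolate in step 4.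

**Step 15.** The ketol equilibrium may not drain into the lactone: retro-aldol or oxidative loss of the enediol, or an unfavourable equilibrium, would stop the transposition. The fallback separates reduction, ring closure and oxidation. It sets out from 24: NaBH4 in MeOH at −40 °C gives the diol F6. PPTS in toluene at 80 °C lactonises only the epimer with the C27 hydroxyl cis to C22, giving the hydroxy lactone F7; diol that cannot lactonise is re-oxidised and recycled. Dess–Martin oxidation of the C8 hydroxyl returns to the route at 26.

**Step 18.** Addition to the wrong face of C8 is possible, because the vicinal lactone oxygen and the concave shape near C27 may oppose the auxiliary. The relative configuration at C7 rests on a steric model only, and ketimine enolisation could compete. The fallback moves stereocontrol from the auxiliary to a chiral catalyst and uses the butenolide itself as pronucleophile. It sets out from 26: condensation with P,P-diphenylphosphinothioic amide and Ti(OEt)4 gives the N-thiophosphinoyl ketimine F8. A direct catalytic vinylogous Mannich reaction with 28, using Cu(MeCN)4PF6, a chiral bisphosphine and Et3N, gives the adduct F9. HCl in MeOH removes the thiophosphinoyl and TBS groups and returns to the route at 31.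

## Further compounds

F1 | step 12 | iodo enone: C14 iodide, C28 alcohol, C27 ketone, 5-oxocyclopent-1-enyl on C21 | O=C1CC[C@@](CO[Si](c2ccccc2)(c2ccccc2)C(C)(C)C)([C@@H](CO)CI)[C@@]1(CCC(=O)OC)C3=CCCC3=O
F2 | step 12 | iodo allylic alcohol (C16 epimers) | O=C1CC[C@@](CO[Si](c2ccccc2)(c2ccccc2)C(C)(C)C)([C@@H](CO)CI)[C@@]1(CCC(=O)OC)C3=CCCC3O
F3 | step 12 | iodo carbonate: C14 iodide, C28 OTBS, C16 methyl carbonate | O=C1CC[C@@](CO[Si](c2ccccc2)(c2ccccc2)C(C)(C)C)([C@@H](CO[Si](C)(C)C(C)(C)C)CI)[C@@]1(CCC(=O)OC)C3=CCCC3OC(=O)OC
F4 | step 12 | allylated bis-sulfone: C16–C15 formed, C14 iodide retained | O=C1CC[C@@](CO[Si](c2ccccc2)(c2ccccc2)C(C)(C)C)([C@@H](CO[Si](C)(C)C(C)(C)C)CI)[C@@]1(CCC(=O)OC)C3=CCC[C@@H]3C(S(=O)(=O)c4ccccc4)S(=O)(=O)c4ccccc4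
F5 | step 3 | tertiary aldol: C21 bonded to C20 bearing OH, dioxolane at C16 | O=C1CC[C@@](CO[Si](c2ccccc2)(c2ccccc2)C(C)(C)C)(C(=C)CO[Si](C)(C)C(C)(C)C)C1C3(O)CCCC34OCCO4
F6 | step 15 | C8,C27 diol methyl ester (epimers) | OC1C(O)C[C@@]2(CO[Si](c3ccccc3)(c3ccccc3)C(C)(C)C)[C@H](CC[C@H]4CCC=C4[C@@]12CCC(=O)OC)CO[Si](C)(C)C(C)(C)C
F7 | step 15 | C8 hydroxy δ-lactone | OC1C[C@@]2(CO[Si](c3ccccc3)(c3ccccc3)C(C)(C)C)[C@H](CC[C@H]4CCC=C4[C@]25CCC(=O)O[C@H]15)CO[Si](C)(C)C(C)(C)C
F8 | step 18 | N-(diphenylthiophosphinoyl) ketimine at C8 | S=P(N=C1C[C@@]2(CO[Si](c3ccccc3)(c3ccccc3)C(C)(C)C)[C@H](CC[C@H]4CCC=C4[C@]25CCC(=O)O[C@H]15)CO[Si](C)(C)C(C)(C)C)(c6ccccc6)c6ccccc6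
F9 | step 18 | thiophosphinamide butenolide adduct | CC1=CC(=O)O[C@@H]1[C@]2(NP(=S)(c7ccccc7)c7ccccc7)C[C@@]3(CO[Si](c4ccccc4)(c4ccccc4)C(C)(C)C)[C@H](CC[C@H]5CCC=C5[C@]36CCC(=O)O[C@H]26)CO[Si](C)(C)C(C)(C)C
A1 | alternative 1 | 2-allyl-3-alkenyl-3-(silyloxymethyl)cyclopentanone with C10 set (three-carbon alkenyl unit) | O=C1CC[C@@](CO[Si](C)(C)C(C)(C)C)(C(=C)CO[Si](C)(C)C(C)(C)C)[C@@H]1CC=C
A2 | alternative 1 | 3-[(tert-butyldimethylsilyloxy)methyl]cyclopent-2-en-1-one | O=C1CCC(CO[Si](C)(C)C(C)(C)C)=C1
A3 | alternative 2 | C18 enone of the O-silylated target | C[C@@]12CC(=O)O[C@@H]1[C@]13C[C@@]4(CO[Si](C)(C)C(C)(C)C)[C@H](CC[C@H]5CC(=O)C=C5[C@]45CCC(=O)O[C@H]15)CN3C2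
A4 | alternative 2 | enyne precursor: ethynyl on C21 and but-3-enyl on C13 | C#C[C@@]12CCC(=O)O[C@@H]1[C@]34C[C@@]2(CO[Si](C)(C)C(C)(C)C)[C@H](CCC=C)CN3C[C@]5(C)CC(=O)O[C@H]45
A5 | alternative 3 | cyclopentane amino alcohol with N-methoxyamine at C8 and hydroxyl at C27 | C[C@@]1(CO[Si](C)(C)C(C)(C)C)CC(=O)O[C@@H]1[C@]2(NOC)C[C@@]3(COCc5ccc(OC)cc5)[C@H](CC[C@H]4CCC=C4[C@@]3(CCC(=O)OC)[C@@H]2O)CO[Si](C)(C)C(C)(C)C
A6 | alternative 3 | aldehyde O-methyl ketoxime precursor | C[C@@]1(CO[Si](C)(C)C(C)(C)C)CC(=O)O[C@@H]1C(=NOC)C[C@@]2(COCc3ccc(OC)cc3)[C@H](CC[C@H]4CCC=C4[C@@]2(CCC(=O)OC)C=O)CO[Si](C)(C)C(C)(C)C
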